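Remark on the chemistry (numbering assumption): rings are lettered A to H from the 2,4,6-trihydroxyphenyl end to the 3,4,5-trihydroxyphenyl end, and in each ring position 1 is the carbon whose ether oxygen points toward ring A (in ring A, its only ether carbon).

## The problem

The target is a linear chain of eight oxygenated benzene rings joined only by seven diaryl ether bonds. It has twenty-one free hydroxyls and no stereocentre, so the whole task is to decide which oxygen ends up on which carbon. Rings B, D and F are 3,5-dihydroxy-1,4-phenylene units, rings C, E and G are 3,4,5-trihydroxy-1,2-phenylene units, ring A is a 2,4,6-trihydroxyphenyl cap and ring H a 3,4,5-trihydroxyphenyl cap. Every ring is electron-rich and every ether carbon has oxygenated neighbours, so the ether bonds cannot be made by substitution on the rings as they stand, and copper-mediated couplings of such hindered, donor-laden partners are unreliable. The free polyphenol, with its pyrogallol- and phloroglucinol-type rings, is oxidised by air in base and attacked by electrophiles. The hydroxyls must therefore stay masked to the last step, the unmasking must be non-oxidative, and the phenoxides used on the way must be kept from air. The chain repeats itself: in each of rings C, E and G, position 1 carries the hindered oxygen of the preceding 1,4-ring (flanked by two methoxy groups) and position 2 the unhindered oxygen of the following ring. The enabling feature is that E1 lies para to E4 and E2 ortho to E3. If the E3 and E4 hydroxyls are carried as formyl groups, both ether carbons become activated C–F positions of one small arene, the dialdehyde 5, and Baeyer–Villiger oxidation later turns the formyl groups into the hydroxyls. Ring E sits in the middle, so this cut also divides the octamer into a tetramer and a trimer, and the same positional relation holds in rings C and G.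

## Retrosynthesis

**35 from 34.** The nineteen O–CH3 bonds of the octamer diol 34 are cut last. Methyl ethers are chosen over benzyl ethers because they are small and survive hot carbonate, peracid and the hydrogenolyses that remove two temporary benzyl groups. The forward reaction is one exhaustive Lewis-acid ether cleavage that must leave the seven diaryl ether bonds alone.

**34 from 32.** The E3–O and E4–O bonds are traced back to the two C–CHO bonds of the octamer dialdehyde 32. This is preferred to carrying E3 and E4 as ethers because the formyl groups are exactly what activates the neighbouring ether carbons in the preceding step. The forward reaction is a double Baeyer–Villiger oxidation with cleavage of the bis(formate) 33.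

**32 from 19, 5 and 30.** The E1–O and E2–O bonds are cut together. This is the most convergent cut in the molecule (four rings, one ring, three rings), and both bonds fall on a carbon para or ortho to a formyl group. Cutting D1–O/C2 or F4–O/G1 instead would give less balanced halves and no activated carbon. The precursors are the tetramer phenol 19, the trimer phenol 30 and the difluorodialdehyde 5. The forward reaction must place the hindered D4 phenoxide on E1 and the unhindered F1 phenoxide on E2, through the monofluoride 31.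

**19 from 10, 5 and 13.** Ring C has the same substitution pattern as ring E, so the same linchpin is used again. The phenol 19 comes from its benzyl ether 18, which comes from the catechol 17 by methylation. The catechol 17 comes from the dialdehyde 15 by way of the bis(formate) 16, and 15 is the union of the A–B phenol 10, the linchpin 5 and the benzyl-protected ring D phenol 13, by way of the monofluoride 14. A benzyl group masks D4–OH because this oxygen must stay distinct from the C3 and C4 oxygens that are methylated. Using 5 here also tests the key reaction on cheap material.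

**30 from 23, 5 and 24.** Ring G is again the same pattern. The phenol 30 comes from the benzyl ether 29, 29 from the catechol 28, and 28 from the dialdehyde 26 by way of the bis(formate) 27. The dialdehyde 26 is the union of the benzyl-protected ring F phenol 23 (hindered, goes on G1), the linchpin 5 and 3,4,5-trimethoxyphenol 24 (unhindered, goes on G2), by way of the monofluoride 25.

**Small phenols.** The A–B phenol 10 comes from the aldehyde 8 by Dakin-type oxidation through the formate 9, and 8 from 2,4,6-trimethoxyphenol 6 and 4-fluoro-2,6-dimethoxybenzaldehyde 7 by cutting the B1–O bond para to the formyl group. The ring D phenol 13 comes from 4-(benzyloxy)-3,5-dimethoxybenzaldehyde 11 through the formate 12. The ring F phenol 23 comes from 4-hydroxy-2,6-dimethoxybenzaldehyde 20 by benzylation to 21 and oxidation through the formate 22. All three use the formyl-to-hydroxyl exchange that the key step relies on.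

**5 from 1.** The C–CHO bond next to fluorine is cut. The aldehyde 1 already has the methoxy group, both fluorines and one formyl group in place. The forward reaction is an ortho-metalation directed by the masked formyl group (intermediates 2, 3, 4) and must prefer the position beside that group over the position between methoxy and fluorine.

## Roads not taken

**Alternative 1:** Ring G is cut at G5–G6 and built from dimethyl squarate A2. The vinyl ether A4 of the A–F hexamer would be lithiated and added to A2, and the adduct protected to give the cyclobutenone A3. Heating A3 would open the four-membered ring to a dienylketene that closes by 6π electrocyclisation and tautomerises to the heptamer phenol A1. The merit is real: all five oxygens of ring G arrive with fixed positions and are differentiated (G5 free, G2 as a methoxymethyl ether), with no site-selectivity question. The weak points are structural: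
- Only one of the three 1,2-diaryloxy rings is solved, and rings C and E must already be in A4.
- α-Lithiation of A4 competes with metalation at the many ring positions flanked by oxygens.
- After the ring expansion the G2–O–H1 bond still has to be made by arylating a hindered G2 phenol with an unactivated trimethoxyphenyl donor, the kind of coupling the target makes hardest.
- The sequence is linear from the hexamer onward.

In positional certainty for ring G this road is better than the chosen plan. The chosen plan sets against it one reagent, 5, that serves rings C, E and G alike and a convergent end-game.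

**Alternative 2:** Ring A is cut at A4–A5 and folded from the aryloxy triketide diester A6 by base-mediated Claisen condensation, giving the octamer A5 with ring A as a methyl trihydroxybenzoate. It is biomimetic and delivers ring A with free hydroxyls, so three fewer ethers would have to be cleaved at the end; in that respect it is slightly better. Its weak points:
- Ring A is the ring that needs no synthesis, since it is available as 6.
- A6 requires putting the B1 oxygen of a complete B–H heptamer on the central carbon of a 3,5-dioxoheptanedioate, a substrate prone to enolisation, retro-Claisen cleavage and pyrone formation.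
- The extra ester has to be removed.
- All three hard rings and all seven ether bonds remain to be made by other means.

The chosen plan answers this by spending its key step on the middle of the chain, where the real difficulty lies.

**Alternative 3:** The four C–O bonds at C4, E4, G4 and H4 are traced to formyl groups, and the tetraaldehyde A8 is oxidised fourfold with peracid to the tetraphenol A7. A8 would come from a linear chain of para-activated substitutions, ring by ring, using 7 for rings B, D, F and H and a 3-hydroxy analogue such as A9 for rings C, E and G. This road is closest in spirit to the chosen one and in one respect stronger: every ether bond is formed para to a formyl group, so no fluoride has to react while deactivated by a para methoxy group, and no choice between two fluorides arises. Its weak points: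
- It is strictly linear over seven extensions.
- The C4, E4 and G4 formyl groups must survive the oxidations that unmask the B4, D4 and F4 hydroxyls, which asks for selectivity between nearly identical aldehydes or for extra protecting groups.
- The nucleophiles at C2, E2 and G2 are flanked by an aryloxy and a methoxy group.
- A9 is not a stock compound.

The chosen plan gives up uniform para activation and accepts a harder second displacement at E2. In return it gets a 4 + 1 + 3 assembly with a longest linear sequence of nine steps and two small-scale rehearsals of its key reaction.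

Key step: step 15

## Route

Step 1
Reactants: 1 4,5-difluoro-2-methoxybenzaldehyde
Product: 5 3,4-difluoro-6-methoxybenzene-1,2-dicarbaldehyde, via lithium α-amino alkoxide 2 (not isolated), via ortho-lithiated amino alkoxide 3 (not isolated), via dilithium bis(hemiaminal) alkoxide 4 (not isolated)
Conditions: LiN(Me)CH2CH2NMe2 (from N,N,N'-trimethylethylenediamine and n-BuLi), THF, −78 → −40 °C; n-BuLi, −78 °C; DMF, −78 → 0 °C; 1 M HCl
Reagents that add atoms: N,N-dimethylformamide, CN(C)C=O
Why: Directed ortho-metalation of an α-amino alkoxide formed in the flask, followed by formylation: the chelating amino alkoxide of 2 and the adjacent fluorine should steer n-BuLi to the ring carbon beside the masked formyl group in preference to the one between methoxy and fluorine; 3 is kept at −78 °C so that LiF is not lost, DMF gives 4, and acid releases both formyl groups.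

Step 2
Reactants: 6 2,4,6-trimethoxyphenol; 7 4-fluoro-2,6-dimethoxybenzaldehyde
Product: 8 2,6-dimethoxy-4-(2,4,6-trimethoxyphenoxy)benzaldehyde
Conditions: K2CO3, DMSO, 110 °C, Ar
Reagents that add atoms: none
Why: Nucleophilic aromatic substitution (addition–elimination) of a fluoride para to a formyl group by an electron-rich phenoxide; the two methoxy groups of 7 are meta to the reacting carbon and do not oppose the Meisenheimer adduct.

Step 3
Reactants: 8 2,6-dimethoxy-4-(2,4,6-trimethoxyphenoxy)benzaldehyde
Product: 10 2,6-dimethoxy-4-(2,4,6-trimethoxyphenoxy)phenol, via aryl formate 9 (not isolated)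
Conditions: mCPBA, CH2Cl2, 0 °C → rt; then MeOH, K2CO3 (cat.), 0 °C
Reagents that add atoms: 3-chloroperoxybenzoic acid (mCPBA), OOC(=O)c1cccc(Cl)c1
Why: Baeyer–Villiger (Dakin-type) oxidation of a benzaldehyde with two ortho methoxy groups and a para aryloxy group, in which the electron-rich aryl group migrates in preference to hydrogen; the formate 9 is cleaved by methanolysis.

Step 4
Reactants: 11 4-(benzyloxy)-3,5-dimethoxybenzaldehyde
Product: 13 4-(benzyloxy)-3,5-dimethoxyphenol, via aryl formate 12 (not isolated)
Conditions: mCPBA, CH2Cl2, 0 °C → rt; then MeOH, K2CO3 (cat.), 0 °C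
Reagents that add atoms: 3-chloroperoxybenzoic acid (mCPBA), OOC(=O)c1cccc(Cl)c1
Why: Baeyer–Villiger oxidation of a 3,4,5-trialkoxybenzaldehyde, a standard entry to 3,4,5-trialkoxyphenols; the para benzyloxy group drives aryl migration and is inert to peracid.

Step 5
Reactants: 10 2,6-dimethoxy-4-(2,4,6-trimethoxyphenoxy)phenol; 5 3,4-difluoro-6-methoxybenzene-1,2-dicarbaldehyde; 13 4-(benzyloxy)-3,5-dimethoxyphenol
Product: 15 3-[4-(benzyloxy)-3,5-dimethoxyphenoxy]-4-[2,6-dimethoxy-4-(2,4,6-trimethoxyphenoxy)phenoxy]-6-methoxybenzene-1,2-dicarbaldehyde (tetramer A–D dialdehyde), via monofluoride 14 (not isolated)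
Conditions: 10, 5, Cs2CO3, DMSO, 4 Å MS, 20 → 40 °C, Ar; then 13, Cs2CO3, 80 °C
Reagents that add atoms: none
Why: Sequential nucleophilic aromatic substitution on a difluorobenzaldehyde: the hindered phenoxide of 10 takes the fluoride para to a formyl group (C1 of ring C), then the unhindered phenoxide of 13 takes the fluoride ortho to the other formyl group (C2) at higher temperature; this is the key union run on small partners.

Step 6
Reactants: 15 tetramer A–D dialdehyde
Product: 17 3-[4-(benzyloxy)-3,5-dimethoxyphenoxy]-4-[2,6-dimethoxy-4-(2,4,6-trimethoxyphenoxy)phenoxy]-6-methoxybenzene-1,2-diol, via bis(formate) 16 (not isolated)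
Conditions: mCPBA, CH2Cl2, −10 → 0 °C; then MeOH, K2CO3 (cat.), 0 °C, Ar
Reagents that add atoms: 3-chloroperoxybenzoic acid (mCPBA), OOC(=O)c1cccc(Cl)c1
Why: Double Baeyer–Villiger oxidation; each formyl group has an ortho oxygen donor (methoxy or aryloxy) that favours aryl migration, and the benzyl and methyl ethers are inert to peracid at low temperature.

Step 7
Reactants: 17 the catechol from step 6
Product: 18 2-(benzyloxy)-5-{6-[2,6-dimethoxy-4-(2,4,6-trimethoxyphenoxy)phenoxy]-2,3,4-trimethoxyphenoxy}-1,3-dimethoxybenzene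
Conditions: MeI, K2CO3, DMF, rt, Ar
Reagents that add atoms: iodomethane, CI
Why: Williamson O-methylation of both catechol hydroxyls, run under argon because the catechol dianion is air-sensitive; it completes the trimethoxy pattern of ring C.

Step 8
Reactants: 18 the D4 benzyl ether from step 7
Product: 19 4-{6-[2,6-dimethoxy-4-(2,4,6-trimethoxyphenoxy)phenoxy]-2,3,4-trimethoxyphenoxy}-2,6-dimethoxyphenol (tetramer A–D phenol, D4–OH)
Conditions: H2 (1 atm), Pd/C, EtOAc/MeOH, rt
Reagents that add atoms: none
Why: Hydrogenolysis of a benzyl aryl ether; methyl ethers and diaryl ethers are untouched, and no reducible group remains once the formyl groups have been converted.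

Step 9
Reactants: 20 4-hydroxy-2,6-dimethoxybenzaldehyde
Product: 21 4-(benzyloxy)-2,6-dimethoxybenzaldehyde
Conditions: BnBr, K2CO3, DMF, rt
Reagents that add atoms: benzyl bromide, BrCc1ccccc1
Why: Williamson O-benzylation of an acidic para-formyl phenol.

Step 10
Reactants: 21 4-(benzyloxy)-2,6-dimethoxybenzaldehyde
Product: 23 4-(benzyloxy)-2,6-dimethoxyphenol, via aryl formate 22 (not isolated)
Conditions: mCPBA, CH2Cl2, 0 °C → rt; then MeOH, K2CO3 (cat.), 0 °C
Reagents that add atoms: 3-chloroperoxybenzoic acid (mCPBA), OOC(=O)c1cccc(Cl)c1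
Why: Baeyer–Villiger oxidation of a 2,4,6-trialkoxybenzaldehyde, the same transformation as step 3, giving the hindered phenol that becomes the F4 oxygen.

Step 11
Reactants: 23 4-(benzyloxy)-2,6-dimethoxyphenol; 5 3,4-difluoro-6-methoxybenzene-1,2-dicarbaldehyde; 24 3,4,5-trimethoxyphenol
Product: 26 4-[4-(benzyloxy)-2,6-dimethoxyphenoxy]-6-methoxy-3-(3,4,5-trimethoxyphenoxy)benzene-1,2-dicarbaldehyde (trimer F–H dialdehyde), via monofluoride 25 (not isolated)
Conditions: 23, 5, Cs2CO3, DMSO, 4 Å MS, 20 → 40 °C, Ar; then 24, Cs2CO3, 80 °C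
Reagents that add atoms: none
Why: Sequential nucleophilic aromatic substitution as in step 5: the hindered phenoxide of 23 goes to the para-activated carbon (G1) and the unhindered phenoxide of 24 to the ortho-activated carbon (G2).

Step 12
Reactants: 26 trimer F–H dialdehyde
Product: 28 4-[4-(benzyloxy)-2,6-dimethoxyphenoxy]-6-methoxy-3-(3,4,5-trimethoxyphenoxy)benzene-1,2-diol, via bis(formate) 27 (not isolated)
Conditions: mCPBA, CH2Cl2, −10 → 0 °C; then MeOH, K2CO3 (cat.), 0 °C, Ar
Reagents that add atoms: 3-chloroperoxybenzoic acid (mCPBA), OOC(=O)c1cccc(Cl)c1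
Why: Double Baeyer–Villiger oxidation as in step 6, with methanolysis of the bis(formate) 27.

Step 13
Reactants: 28 the catechol from step 12
Product: 29 5-(benzyloxy)-1,3-dimethoxy-2-[3,4,5-trimethoxy-2-(3,4,5-trimethoxyphenoxy)phenoxy]benzene
Conditions: MeI, K2CO3, DMF, rt, Ar
Reagents that add atoms: iodomethane, CI
Why: Williamson O-methylation of the catechol, completing the trimethoxy pattern of ring G.

Step 14
Reactants: 29 the F1 benzyl ether from step 13
Product: 30 3,5-dimethoxy-4-[3,4,5-trimethoxy-2-(3,4,5-trimethoxyphenoxy)phenoxy]phenol (trimer F–H phenol, F1–OH)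
Conditions: H2 (1 atm), Pd/C, EtOAc/MeOH, rt
Reagents that add atoms: none
Why: Hydrogenolysis of the benzyl aryl ether frees the unhindered F1 hydroxyl; all other ethers are stable.

Step 15
Reactants: 19 tetramer A–D phenol; 5 3,4-difluoro-6-methoxybenzene-1,2-dicarbaldehyde; 30 trimer F–H phenol
Product: 32 permethylated octamer E3,E4-dicarbaldehyde (ring E: E1–O–D4; E2–O–F1; E3 and E4 formyl; E5 methoxy), via monofluoride 31 (not isolated)
Conditions: 19, 5 (1:1), Cs2CO3, DMSO, 4 Å MS, 20 → 40 °C, Ar; then 30, Cs2CO3, 80 °C
Reagents that add atoms: none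
Why: Two addition–elimination events run in one flask: the caesium phenoxide of 19 adds to C4 of 5 (the future E1), the Meisenheimer anion is delocalised into the para formyl group (future E4) and fluoride leaves to give 31; after 30 and more base are added and the mixture is warmed, the phenoxide of 30 adds to C3 (future E2), the charge resting on the ortho formyl group (future E3), and the second fluoride leaves. The closest known reaction type is the stepwise displacement of ortho- and para-activated fluorides of fluorobenzaldehydes by phenoxides that underlies the usual substitution/Baeyer–Villiger route to diaryl ethers, and steps 5 and 11 run the same union on small partners. No ring is closed and no stereocentre is formed. The step needs site selectivity between the two C–F bonds and a stop after one substitution in the first stage. Both are set by the substrate: the E1 carbon has a para formyl group, no para donor and a hydrogen neighbour, whereas the E2 carbon is deactivated by the para methoxy group and wedged between a formyl group and the first fluorine, and once the first aryloxy group is in place its donation lowers the reactivity of the remaining fluoride further, so the two displacements should be separable by temperature. The 2,6-dimethoxy-flanked phenoxide of 19 is therefore spent on the open E1 position and the ortho-unsubstituted phenoxide of 30 on the crowded E2 position. DMSO in place of DMF avoids competing dimethylamine, molecular sieves keep hydroxide away from the base-sensitive dialdehyde, and argon protects the phenoxides.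

Step 16
Reactants: 32 permethylated octamer E3,E4-dicarbaldehyde
Product: 34 permethylated octamer E3,E4-diol (nineteen methyl ethers; free hydroxyls on E3 and E4), via bis(formate) 33 (not isolated)
Conditions: mCPBA, CH2Cl2, −10 → 0 °C; then MeOH, K2CO3 (cat.), 0 °C, Ar
Reagents that add atoms: 3-chloroperoxybenzoic acid (mCPBA), OOC(=O)c1cccc(Cl)c1
Why: Double Baeyer–Villiger oxidation as in steps 6 and 12: the E4 formyl group (ortho methoxy, para aryloxy) and the E3 formyl group (ortho aryloxy) both sit on an oxygen-rich ring that migrates in preference to hydrogen, and methanolysis of 33 gives the catechol.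

Step 17
Reactants: 34 permethylated octamer E3,E4-diol
Product: 35 CNP0206369.0, the fully hydroxylated octamer
Conditions: BBr3 (excess), CH2Cl2, −78 °C → rt, Ar; then H2O, 0 °C
Reagents that add atoms: none
Why: Lewis-acid cleavage of aryl methyl ethers: bromide attacks the methyl carbon of each boron-complexed ether, while diaryl ethers have no carbon open to such attack and stay intact; hydrolysis of the boron aryloxides under argon frees the twenty-one hydroxyls.

## Compound list

1 | 4,5-difluoro-2-methoxybenzaldehyde | COc1cc(F)c(F)cc1C=O | starting material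
2 | lithium (4,5-difluoro-2-methoxyphenyl){[2-(dimethylamino)ethyl](methyl)amino}methanolate | COc1cc(F)c(F)cc1C(O[Li])N(C)CCN(C)C | intermediate
3 | ring-lithiated derivative of 2 (lithium on the carbon between the masked formyl carbon and fluorine) | [Li]c1c(F)c(F)cc(OC)c1C(O[Li])N(C)CCN(C)C | intermediate
4 | dilithium bis(hemiaminal) alkoxide from 3 and DMF | COc1cc(F)c(F)c(C(O[Li])N(C)C)c1C(O[Li])N(C)CCN(C)C | intermediate
5 | 3,4-difluoro-6-methoxybenzene-1,2-dicarbaldehyde | COc1cc(F)c(F)c(C=O)c1C=O | intermediate
6 | 2,4,6-trimethoxyphenol | COc1cc(OC)c(O)c(OC)c1 | starting material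
7 | 4-fluoro-2,6-dimethoxybenzaldehyde | COc1cc(F)cc(OC)c1C=O | starting material
8 | 2,6-dimethoxy-4-(2,4,6-trimethoxyphenoxy)benzaldehyde | COc1cc(OC)c(Oc2cc(OC)c(C=O)c(OC)c2)c(OC)c1 | intermediate
9 | 2,6-dimethoxy-4-(2,4,6-trimethoxyphenoxy)phenyl formate | COc1cc(OC)c(Oc2cc(OC)c(OC=O)c(OC)c2)c(OC)c1 | intermediate
10 | 2,6-dimethoxy-4-(2,4,6-trimethoxyphenoxy)phenol | COc1cc(OC)c(Oc2cc(OC)c(O)c(OC)c2)c(OC)c1 | intermediate
11 | 4-(benzyloxy)-3,5-dimethoxybenzaldehyde | COc1cc(C=O)cc(OC)c1OCc1ccccc1 | starting material
12 | 4-(benzyloxy)-3,5-dimethoxyphenyl formate | COc1cc(OC=O)cc(OC)c1OCc1ccccc1 | intermediate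
13 | 4-(benzyloxy)-3,5-dimethoxyphenol | COc1cc(O)cc(OC)c1OCc1ccccc1 | intermediate
14 | 4-[2,6-dimethoxy-4-(2,4,6-trimethoxyphenoxy)phenoxy]-3-fluoro-6-methoxybenzene-1,2-dicarbaldehyde | COc1cc(Oc2c(OC)cc(Oc3c(OC)cc(OC)cc3OC)cc2OC)c(F)c(C=O)c1C=O | intermediate
15 | 3-[4-(benzyloxy)-3,5-dimethoxyphenoxy]-4-[2,6-dimethoxy-4-(2,4,6-trimethoxyphenoxy)phenoxy]-6-methoxybenzene-1,2-dicarbaldehyde | COc1cc(Oc2c(OC)cc(Oc3c(OC)cc(OC)cc3OC)cc2OC)c(Oc2cc(OC)c(OCc3ccccc3)c(OC)c2)c(C=O)c1C=O | intermediate
16 | 3-[4-(benzyloxy)-3,5-dimethoxyphenoxy]-4-[2,6-dimethoxy-4-(2,4,6-trimethoxyphenoxy)phenoxy]-6-methoxy-1,2-phenylene diformate | COc1cc(Oc2c(OC)cc(Oc3c(OC)cc(OC)cc3OC)cc2OC)c(Oc2cc(OC)c(OCc3ccccc3)c(OC)c2)c(OC=O)c1OC=O | intermediate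
17 | 3-[4-(benzyloxy)-3,5-dimethoxyphenoxy]-4-[2,6-dimethoxy-4-(2,4,6-trimethoxyphenoxy)phenoxy]-6-methoxybenzene-1,2-diol | COc1cc(Oc2c(OC)cc(Oc3c(OC)cc(OC)cc3OC)cc2OC)c(Oc2cc(OC)c(OCc3ccccc3)c(OC)c2)c(O)c1O | intermediate
18 | 2-(benzyloxy)-5-{6-[2,6-dimethoxy-4-(2,4,6-trimethoxyphenoxy)phenoxy]-2,3,4-trimethoxyphenoxy}-1,3-dimethoxybenzene | COc1cc(Oc2c(OC)cc(Oc3c(OC)cc(OC)cc3OC)cc2OC)c(Oc2cc(OC)c(OCc3ccccc3)c(OC)c2)c(OC)c1OC | intermediate
19 | 4-{6-[2,6-dimethoxy-4-(2,4,6-trimethoxyphenoxy)phenoxy]-2,3,4-trimethoxyphenoxy}-2,6-dimethoxyphenol (tetramer A–D phenol) | COc1cc(Oc2c(OC)cc(Oc3c(OC)cc(OC)cc3OC)cc2OC)c(Oc2cc(OC)c(O)c(OC)c2)c(OC)c1OC | intermediate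
20 | 4-hydroxy-2,6-dimethoxybenzaldehyde | COc1cc(O)cc(OC)c1C=O | starting material
21 | 4-(benzyloxy)-2,6-dimethoxybenzaldehyde | COc1cc(OCc2ccccc2)cc(OC)c1C=O | intermediate
22 | 4-(benzyloxy)-2,6-dimethoxyphenyl formate | COc1cc(OCc2ccccc2)cc(OC)c1OC=O | intermediate
23 | 4-(benzyloxy)-2,6-dimethoxyphenol | COc1cc(OCc2ccccc2)cc(OC)c1O | intermediate
24 | 3,4,5-trimethoxyphenol | COc1cc(O)cc(OC)c1OC | starting material
25 | 4-[4-(benzyloxy)-2,6-dimethoxyphenoxy]-3-fluoro-6-methoxybenzene-1,2-dicarbaldehyde | COc1cc(Oc2c(OC)cc(OCc3ccccc3)cc2OC)c(F)c(C=O)c1C=O | intermediate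
26 | 4-[4-(benzyloxy)-2,6-dimethoxyphenoxy]-6-methoxy-3-(3,4,5-trimethoxyphenoxy)benzene-1,2-dicarbaldehyde | COc1cc(Oc2c(OC)cc(OCc3ccccc3)cc2OC)c(Oc2cc(OC)c(OC)c(OC)c2)c(C=O)c1C=O | intermediate
27 | 4-[4-(benzyloxy)-2,6-dimethoxyphenoxy]-6-methoxy-3-(3,4,5-trimethoxyphenoxy)-1,2-phenylene diformate | COc1cc(Oc2c(OC)cc(OCc3ccccc3)cc2OC)c(Oc2cc(OC)c(OC)c(OC)c2)c(OC=O)c1OC=O | intermediate
28 | 4-[4-(benzyloxy)-2,6-dimethoxyphenoxy]-6-methoxy-3-(3,4,5-trimethoxyphenoxy)benzene-1,2-diol | COc1cc(Oc2c(OC)cc(OCc3ccccc3)cc2OC)c(Oc2cc(OC)c(OC)c(OC)c2)c(O)c1O | intermediate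
29 | 5-(benzyloxy)-1,3-dimethoxy-2-[3,4,5-trimethoxy-2-(3,4,5-trimethoxyphenoxy)phenoxy]benzene | COc1cc(Oc2c(OC)cc(OCc3ccccc3)cc2OC)c(Oc2cc(OC)c(OC)c(OC)c2)c(OC)c1OC | intermediate
30 | 3,5-dimethoxy-4-[3,4,5-trimethoxy-2-(3,4,5-trimethoxyphenoxy)phenoxy]phenol (trimer F–H phenol) | COc1cc(Oc2c(OC)cc(O)cc2OC)c(Oc2cc(OC)c(OC)c(OC)c2)c(OC)c1OC | intermediate
31 | 3-fluoro-6-methoxybenzene-1,2-dicarbaldehyde bearing at C4 the D4 oxygen of the permethylated tetramer A–D | COc1cc(Oc2c(OC)cc(Oc3c(OC)c(OC)c(OC)cc3Oc3c(OC)cc(Oc4c(OC)cc(OC)cc4OC)cc3OC)cc2OC)c(F)c(C=O)c1C=O | intermediate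
32 | permethylated octamer with ring E as 3,4-diformyl-5-methoxy-1,2-phenylene (E1–O–D4, E2–O–F1) | COc1cc(Oc2c(OC)cc(Oc3c(OC)c(OC)c(OC)cc3Oc3c(OC)cc(Oc4c(OC)cc(OC)cc4OC)cc3OC)cc2OC)c(Oc2cc(OC)c(Oc3cc(OC)c(OC)c(OC)c3Oc3cc(OC)c(OC)c(OC)c3)c(OC)c2)c(C=O)c1C=O | intermediate
33 | E3,E4-bis(formate) of the octamer diol 34 | COc1cc(Oc2c(OC)cc(Oc3c(OC)c(OC)c(OC)cc3Oc3c(OC)cc(Oc4c(OC)cc(OC)cc4OC)cc3OC)cc2OC)c(Oc2cc(OC)c(Oc3cc(OC)c(OC)c(OC)c3Oc3cc(OC)c(OC)c(OC)c3)c(OC)c2)c(OC=O)c1OC=O | intermediate
34 | octamer with free hydroxyls at E3 and E4 and nineteen methyl ethers | COc1cc(Oc2c(OC)cc(Oc3c(OC)c(OC)c(OC)cc3Oc3c(OC)cc(Oc4c(OC)cc(OC)cc4OC)cc3OC)cc2OC)c(Oc2cc(OC)c(Oc3cc(OC)c(OC)c(OC)c3Oc3cc(OC)c(OC)c(OC)c3)c(OC)c2)c(O)c1O | intermediate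
35 | CNP0206369.0 (octamer with twenty-one free hydroxyls) | Oc1cc(O)c(Oc2cc(O)c(Oc3cc(O)c(O)c(O)c3Oc3cc(O)c(Oc4cc(O)c(O)c(O)c4Oc4cc(O)c(Oc5cc(O)c(O)c(O)c5Oc5cc(O)c(O)c(O)c5)c(O)c4)c(O)c3)c(O)c2)c(O)c1 | target

## Step count and risks

Total step count: 17. Longest linear sequence: 9 steps (steps 2, 3, 5, 6, 7, 8, 15, 16, 17).

**Step 15 (key step; steps 5 and 11 share the risk and serve as its test).** Three things are most likely to go wrong:
- The second displacement may stall at the E2 carbon, which is deactivated by the para methoxy group and the new ortho aryloxy group and is sterically crowded.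
- During the long heating the dialdehyde may be destroyed by base (hydride transfer between the neighbouring formyl groups if any hydroxide is present).
- The aryloxy group already on E1, which is itself para to a formyl group, may be exchanged by the second phenoxide, scrambling the two fragments.

Fallback: make the E2–O bond by copper catalysis instead of substitution of fluoride.
- Setting out from 7, bromination (NBS, MeCN) at the position activated by both methoxy groups should give 3-bromo-4-fluoro-2,6-dimethoxybenzaldehyde F1.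
- The phenoxide of 19 displaces the fluoride para to the formyl group (Cs2CO3, DMSO) to give the bromo aldehyde F2.
- Ullmann-type etherification of F2 with 30 (CuI, N,N-dimethylglycine, Cs2CO3, dioxane, 100 °C) gives the octamer E4-monoaldehyde F3, with E3 already a methoxy group.
- Baeyer–Villiger oxidation (mCPBA) gives the formate F4 and methanolysis the octamer E4-phenol F5.
- BBr3 cleavage of the twenty methyl ethers of F5 returns to the route at 35.

**Step 1.** Metalation may occur at the ring position between the methoxy group and fluorine instead of beside the amino alkoxide, and warming of the lithiated species can eliminate LiF to an aryne. Fallback: a silyl blocking sequence that uses this bias instead of fighting it.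
- Setting out from 1, acetalisation (ethylene glycol, TsOH) gives 2-(4,5-difluoro-2-methoxyphenyl)-1,3-dioxolane F6.
- n-BuLi then Me3SiCl silylates the position between methoxy and fluorine to give the silyl acetal F7.
- s-BuLi then DMF formylates the only remaining ring position to give the silyl acetal aldehyde F8.
- Fluoride-mediated protodesilylation (CsF, wet DMF) gives the acetal aldehyde F9, and aqueous HCl returns to the route at 5.

**Step 16 (steps 6 and 12 share the risk and serve as its test).** Oxygen insertion at the second, doubly flanked E3 formyl group may be incomplete or may give the carboxylic acid by hydride migration. The 3-chlorobenzoic acid formed may promote cyclisation of the E3 formyl group onto the electron-rich ring F. The peracid may also hydroxylate the donor-rich rings on prolonged exposure. A solid hydrogencarbonate buffer can be added, but the fallback changes the second oxidation to a base-mediated one. Setting out from 32, one equivalent of mCPBA at −20 °C should convert the more electron-rich E4 formyl group to the monoformate F10. Methanolysis gives the E4-hydroxy E3-aldehyde F11, an ortho-hydroxybenzaldehyde. Classical Dakin oxidation with alkaline hydrogen peroxide (H2O2, NaOH, THF/H2O, 0 °C, Ar) then returns to the route at 34.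

**Step 17.** Cleavage of nineteen ethers may stop short when partly demethylated boron aryloxides precipitate, and the product may be oxidised by air during isolation. Fallback: setting out from 34, the crude demethylation mixture is acetylated (Ac2O, pyridine) to the henicosaacetate F12, which is stable and can be purified by chromatography, with under-demethylated fractions resubmitted to BBr3. Acidic methanolysis (HCl in MeOH from AcCl, rt, Ar) then returns to the route at 35.

## Further compounds

F1 | step 15 | 3-bromo-4-fluoro-2,6-dimethoxybenzaldehyde | COc1cc(F)c(Br)c(OC)c1C=O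
F2 | step 15 | 3-bromo-2,6-dimethoxybenzaldehyde bearing at C4 the D4 oxygen of the permethylated tetramer A–D | COc1cc(Oc2c(OC)cc(Oc3c(OC)c(OC)c(OC)cc3Oc3c(OC)cc(Oc4c(OC)cc(OC)cc4OC)cc3OC)cc2OC)c(Br)c(OC)c1C=O
F3 | step 15 | permethylated octamer with ring E as 4-formyl-3,5-dimethoxy-1,2-phenylene | COc1cc(Oc2c(OC)cc(Oc3c(OC)c(OC)c(OC)cc3Oc3c(OC)cc(Oc4c(OC)cc(OC)cc4OC)cc3OC)cc2OC)c(Oc2cc(OC)c(Oc3cc(OC)c(OC)c(OC)c3Oc3cc(OC)c(OC)c(OC)c3)c(OC)c2)c(OC)c1C=O
F4 | step 15 | E4 formate of the octamer phenol F5 | COc1cc(Oc2c(OC)cc(Oc3c(OC)c(OC)c(OC)cc3Oc3c(OC)cc(Oc4c(OC)cc(OC)cc4OC)cc3OC)cc2OC)c(Oc2cc(OC)c(Oc3cc(OC)c(OC)c(OC)c3Oc3cc(OC)c(OC)c(OC)c3)c(OC)c2)c(OC)c1OC=O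
F5 | step 15 | octamer with a free hydroxyl at E4 and twenty methyl ethers | COc1cc(Oc2c(OC)cc(Oc3c(OC)c(OC)c(OC)cc3Oc3c(OC)cc(Oc4c(OC)cc(OC)cc4OC)cc3OC)cc2OC)c(Oc2cc(OC)c(Oc3cc(OC)c(OC)c(OC)c3Oc3cc(OC)c(OC)c(OC)c3)c(OC)c2)c(OC)c1O
F6 | step 1 | 2-(4,5-difluoro-2-methoxyphenyl)-1,3-dioxolane | COc1cc(F)c(F)cc1C1OCCO1
F7 | step 1 | 2-[4,5-difluoro-2-methoxy-3-(trimethylsilyl)phenyl]-1,3-dioxolane | COc1c([Si](C)(C)C)c(F)c(F)cc1C1OCCO1
F8 | step 1 | 2-(1,3-dioxolan-2-yl)-5,6-difluoro-3-methoxy-4-(trimethylsilyl)benzaldehyde | COc1c([Si](C)(C)C)c(F)c(F)c(C=O)c1C1OCCO1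
F9 | step 1 | 2-(1,3-dioxolan-2-yl)-5,6-difluoro-3-methoxybenzaldehyde | COc1cc(F)c(F)c(C=O)c1C1OCCO1
F10 | step 16 | octamer with ring E carrying an E4 formate and an E3 formyl group | COc1cc(Oc2c(OC)cc(Oc3c(OC)c(OC)c(OC)cc3Oc3c(OC)cc(Oc4c(OC)cc(OC)cc4OC)cc3OC)cc2OC)c(Oc2cc(OC)c(Oc3cc(OC)c(OC)c(OC)c3Oc3cc(OC)c(OC)c(OC)c3)c(OC)c2)c(C=O)c1OC=O
F11 | step 16 | octamer with ring E carrying an E4 hydroxyl and an E3 formyl group | COc1cc(Oc2c(OC)cc(Oc3c(OC)c(OC)c(OC)cc3Oc3c(OC)cc(Oc4c(OC)cc(OC)cc4OC)cc3OC)cc2OC)c(Oc2cc(OC)c(Oc3cc(OC)c(OC)c(OC)c3Oc3cc(OC)c(OC)c(OC)c3)c(OC)c2)c(C=O)c1O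
F12 | step 17 | henicosaacetate of 35 | CC(=O)Oc1cc(OC(C)=O)c(Oc2cc(OC(C)=O)c(Oc3cc(OC(C)=O)c(OC(C)=O)c(OC(C)=O)c3Oc3cc(OC(C)=O)c(Oc4cc(OC(C)=O)c(OC(C)=O)c(OC(C)=O)c4Oc4cc(OC(C)=O)c(Oc5cc(OC(C)=O)c(OC(C)=O)c(OC(C)=O)c5Oc5cc(OC(C)=O)c(OC(C)=O)c(OC(C)=O)c5)c(OC(C)=O)c4)c(OC(C)=O)c3)c(OC(C)=O)c2)c(OC(C)=O)c1
A1 | alternative 1 | heptamer A–G with ring G as 5-hydroxy-3,4-dimethoxy-2-(methoxymethoxy)phenyl ether | COc1cc(OC)c(Oc2cc(OC)c(Oc3cc(OC)c(OC)c(OC)c3Oc3cc(OC)c(Oc4cc(OC)c(OC)c(OC)c4Oc4cc(OC)c(Oc5cc(O)c(OC)c(OC)c5OCOC)c(OC)c4)c(OC)c3)c(OC)c2)c(OC)c1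
A2 | alternative 1 | dimethyl squarate | COC1=C(OC)C(=O)C1=O
A3 | alternative 1 | 4-(1-aryloxyvinyl)-4-(methoxymethoxy)-2,3-dimethoxycyclobut-2-en-1-one with aryl = permethylated hexamer A–F bound through the F4 oxygen | COCOC9(C(=C)Oc1c(OC)cc(Oc2c(OC)c(OC)c(OC)cc2Oc2c(OC)cc(Oc3c(OC)c(OC)c(OC)cc3Oc3c(OC)cc(Oc4c(OC)cc(OC)cc4OC)cc3OC)cc2OC)cc1OC)C(OC)=C(OC)C9=O
A4 | alternative 1 | vinyl ether of the permethylated hexamer A–F at the F4 oxygen | C=COc1c(OC)cc(Oc2c(OC)c(OC)c(OC)cc2Oc2c(OC)cc(Oc3c(OC)c(OC)c(OC)cc3Oc3c(OC)cc(Oc4c(OC)cc(OC)cc4OC)cc3OC)cc2OC)cc1OC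
A5 | alternative 2 | octamer with ring A as methyl 2,4,6-trihydroxy-3-aryloxybenzoate and rings B to H permethylated | COC(=O)c1c(O)cc(O)c(Oc2cc(OC)c(Oc3cc(OC)c(OC)c(OC)c3Oc3cc(OC)c(Oc4cc(OC)c(OC)c(OC)c4Oc4cc(OC)c(Oc5cc(OC)c(OC)c(OC)c5Oc5cc(OC)c(OC)c(OC)c5)c(OC)c4)c(OC)c3)c(OC)c2)c1O
A6 | alternative 2 | dimethyl 4-aryloxy-3,5-dioxoheptanedioate with aryl = permethylated heptamer B–H bound through the B1 oxygen | COC(=O)CC(=O)C(Oc1cc(OC)c(Oc2cc(OC)c(OC)c(OC)c2Oc2cc(OC)c(Oc3cc(OC)c(OC)c(OC)c3Oc3cc(OC)c(Oc4cc(OC)c(OC)c(OC)c4Oc4cc(OC)c(OC)c(OC)c4)c(OC)c3)c(OC)c2)c(OC)c1)C(=O)CC(=O)OC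
A7 | alternative 3 | octamer tetraphenol with free hydroxyls on C4, E4, G4 and H4 and seventeen methyl ethers | COc1cc(OC)c(Oc2cc(OC)c(Oc3cc(OC)c(O)c(OC)c3Oc3cc(OC)c(Oc4cc(OC)c(O)c(OC)c4Oc4cc(OC)c(Oc5cc(OC)c(O)c(OC)c5Oc5cc(OC)c(O)c(OC)c5)c(OC)c4)c(OC)c3)c(OC)c2)c(OC)c1
A8 | alternative 3 | octamer tetraaldehyde with formyl groups on C4, E4, G4 and H4 and seventeen methyl ethers | COc1cc(OC)c(Oc2cc(OC)c(Oc3cc(OC)c(C=O)c(OC)c3Oc3cc(OC)c(Oc4cc(OC)c(C=O)c(OC)c4Oc4cc(OC)c(Oc5cc(OC)c(C=O)c(OC)c5Oc5cc(OC)c(C=O)c(OC)c5)c(OC)c4)c(OC)c3)c(OC)c2)c(OC)c1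
A9 | alternative 3 | 4-fluoro-3-hydroxy-2,6-dimethoxybenzaldehyde | COc1cc(F)c(O)c(OC)c1C=O
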